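**Retrosynthetic overview**
- Ring labels: A = 2,4,6-trihydroxyphenoxy ring, B = central bis(aryloxy) ring, C and D = the biphenyl rings (C carries the ether oxygen). Target ⇐ global O-demethylation ⇐ double Baeyer–Villiger; the para-OH groups of rings A and B are carried as formyl groups.
- Ring C–ring D bond ⇐ Suzuki coupling of a ring C aryl iodide with 2,4,6-trimethoxyphenylboronic acid.
- Key disconnection, the ring A–O–ring B ether ⇐ copper-catalysed ring opening of an oxygen-bridged cyclic diaryliodonium salt by syringaldehyde; the same event moves the iodine from ring B to the ring C carbon that will bear ring D.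
- Cyclic iodonium ⇐ oxidative cyclisation of a 2-iodo diaryl ether ⇐ Chan–Lam C–O coupling (ring B–O–ring C) of 5-iodovanillin with 3,5-dimethoxyphenylboronic acid.
- No ring is built; the four aromatic rings are bought and joined in the order B + C, then A, then D (the iodonium ring is only a transient tether).

Assumption: the target has no stereocentre and no stereogenic axis (ring D is symmetric about the biaryl bond), so the achiral compound is the single species asked for and no stereocontrol is needed.

**Route**

Step 1
Reactants: 1 5-iodovanillin (4-hydroxy-3-iodo-5-methoxybenzaldehyde); 2 (3,5-dimethoxyphenyl)boronic acid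
Product: 3 4-(3,5-dimethoxyphenoxy)-3-iodo-5-methoxybenzaldehyde
Conditions: Cu(OAc)2 (2 equiv), pyridine (5 equiv), 4 Å MS, CH2Cl2, air, rt, 24–48 h
Reagents that add atoms: none
Why: Chan–Lam oxidative C–O coupling, in which the acidic di-ortho-substituted phenol binds divalent copper and is arylated by the boronic acid at room temperature, where the aryl iodide and the aldehyde are inert (2,6-diiodophenols are established substrates for this coupling).

Step 2
Reactants: 3 4-(3,5-dimethoxyphenoxy)-3-iodo-5-methoxybenzaldehyde
Product: 5 3-formyl-1,6,8-trimethoxydibenzo[b,e][1,4]iodaoxin-5-ium trifluoromethanesulfonate (cyclic diaryliodonium salt; the iodonium iodine bridges C3 of the benzaldehyde ring to C2 of the dimethoxyphenoxy ring), via hydroxy(triflyloxy)iodoarene 4 (not isolated)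
Conditions: mCPBA (1.05 equiv), TfOH (2.5 equiv, added last), CH2Cl2 (0.05 M), −40 → 0 °C, 30 min; Et2O precipitation
Reagents that add atoms: trifluoromethanesulfonic acid, OS(=O)(=O)C(F)(F)F
Why: One-pot iodoarene oxidation and intramolecular electrophilic aromatic substitution (the standard cyclic diaryliodonium synthesis): acid-activated peracid should oxidise the monovalent iodine within minutes at low temperature, faster than it adds to the aldehyde, and the tethered phloroglucinol-type ring C traps the trivalent iodine at either of its two equivalent ortho carbons through a six-membered transition state.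

Step 3
Reactants: 5 the cyclic diaryliodonium triflate; 6 syringaldehyde (4-hydroxy-3,5-dimethoxybenzaldehyde)
Product: 7 3-(4-formyl-2,6-dimethoxyphenoxy)-4-(2-iodo-3,5-dimethoxyphenoxy)-5-methoxybenzaldehyde
Conditions: CuI (10 mol %), 1,10-phenanthroline (12 mol %), K2CO3 (1.5 equiv), MeCN, 40 °C
Reagents that add atoms: none
Why: Proposed new method: copper-catalysed, regiocontrolled ring-opening O-arylation of an unsymmetrical oxygen-bridged cyclic diaryliodonium salt by a 2,6-disubstituted phenoxide; the monovalent copper phenoxide should insert into the less hindered, formyl-deactivated C(ring B)–I bond because the ring C terminus is a built-in 2,4,6-trioxygenated, di-ortho-substituted (trimethoxyphenyl-type) non-transferable ligand, and C–O reductive elimination from trivalent copper then forms the ring A–O–ring B ether while the iodine stays on ring C at the carbon that must carry ring D (any uncatalysed ligand coupling has the same electronic bias); the closest known reaction types are copper-catalysed ring opening of cyclic diaryliodonium salts by N- and O-nucleophiles and phenol arylation with aryl(2,4,6-trimethoxyphenyl)iodonium salts.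

Step 4
Reactants: 7 the ring C aryl iodide dialdehyde; 8 (2,4,6-trimethoxyphenyl)boronic acid (3 equiv, added in portions)
Product: 9 3-(4-formyl-2,6-dimethoxyphenoxy)-5-methoxy-4-[(2′,4,4′,6,6′-pentamethoxy-[1,1′-biphenyl]-2-yl)oxy]benzaldehyde
Conditions: Pd(OAc)2 (5 mol %), SPhos (10 mol %), K3PO4 (3 equiv), toluene–H2O (10:1), 100 °C
Reagents that add atoms: none
Why: Suzuki–Miyaura coupling with a dialkylbiarylphosphine catalyst, the established solution for tetra-ortho-substituted alkoxy-rich biaryls; excess boronic acid offsets protodeboronation, the aldehydes tolerate K3PO4, and the new axis is not stereogenic because ring D is symmetric.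

Step 5
Reactants: 9 the dialdehyde
Product: 11 3-(4-hydroxy-2,6-dimethoxyphenoxy)-5-methoxy-4-[(2′,4,4′,6,6′-pentamethoxy-[1,1′-biphenyl]-2-yl)oxy]phenol, via bis-formate ester 10 (not isolated)
Conditions: mCPBA (3 equiv), CH2Cl2, 0 °C → rt; then K2CO3 (cat.), MeOH, rt, under N2
Reagents that add atoms: mCPBA (3-chloroperoxybenzoic acid), OOC(=O)c1cccc(Cl)c1
Why: Baeyer–Villiger oxidation: each formyl group sits para to an aryloxy oxygen on an oxygen-rich ring, so aryl migration gives the aryl formates (as for 3,4,5-trialkoxy- and 4-aryloxybenzaldehydes), and mild methanolysis releases the two phenols; no iodine remains to be oxidised.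

Step 6
Reactants: 11 the octamethyl ether diphenol
Product: 12 2′-[2,4-dihydroxy-6-(2,4,6-trihydroxyphenoxy)phenoxy]-[1,1′-biphenyl]-2,4,4′,6,6′-pentol
Conditions: BBr3 (20 equiv), CH2Cl2, −78 °C → rt; then H2O; reverse-phase purification under N2
Reagents that add atoms: none
Why: Exhaustive Lewis-acid aryl methyl ether cleavage (bromide attacks the methyl group of each boron-activated ether) removes all eight O-methyl groups, while diaryl ether and biaryl bonds are inert, which is the usual endgame for phlorotannins.

**Compound list**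
1 | 5-iodovanillin (4-hydroxy-3-iodo-5-methoxybenzaldehyde) | O=Cc1cc(I)c(O)c(OC)c1 | starting material
2 | (3,5-dimethoxyphenyl)boronic acid | COc1cc(OC)cc(c1)B(O)O | starting material
3 | 4-(3,5-dimethoxyphenoxy)-3-iodo-5-methoxybenzaldehyde | O=Cc1cc(I)c(Oc2cc(OC)cc(OC)c2)c(OC)c1 | intermediate
4 | 4-(3,5-dimethoxyphenoxy)-3-[hydroxy(trifluoromethanesulfonyloxy)iodanyl]-5-methoxybenzaldehyde (not isolated) | O=Cc1cc(I(O)OS(=O)(=O)C(F)(F)F)c(Oc2cc(OC)cc(OC)c2)c(OC)c1 | intermediate
5 | 3-formyl-1,6,8-trimethoxydibenzo[b,e][1,4]iodaoxin-5-ium trifluoromethanesulfonate | O=Cc1cc2c(c(OC)c1)Oc1cc(OC)cc(OC)c1[I+]2.[O-]S(=O)(=O)C(F)(F)F | intermediate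
6 | syringaldehyde (4-hydroxy-3,5-dimethoxybenzaldehyde) | O=Cc1cc(OC)c(O)c(OC)c1 | starting material
7 | 3-(4-formyl-2,6-dimethoxyphenoxy)-4-(2-iodo-3,5-dimethoxyphenoxy)-5-methoxybenzaldehyde | O=Cc1cc(Oc2c(OC)cc(C=O)cc2OC)c(Oc2cc(OC)cc(OC)c2I)c(OC)c1 | intermediate
8 | (2,4,6-trimethoxyphenyl)boronic acid | COc1cc(OC)c(B(O)O)c(OC)c1 | starting material
9 | 3-(4-formyl-2,6-dimethoxyphenoxy)-5-methoxy-4-[(2′,4,4′,6,6′-pentamethoxy-[1,1′-biphenyl]-2-yl)oxy]benzaldehyde | O=Cc1cc(Oc2c(OC)cc(C=O)cc2OC)c(Oc2cc(OC)cc(OC)c2-c2c(OC)cc(OC)cc2OC)c(OC)c1 | intermediate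
10 | 3-[4-(formyloxy)-2,6-dimethoxyphenoxy]-5-methoxy-4-[(2′,4,4′,6,6′-pentamethoxy-[1,1′-biphenyl]-2-yl)oxy]phenyl formate (not isolated) | O=COc1cc(Oc2c(OC)cc(OC=O)cc2OC)c(Oc2cc(OC)cc(OC)c2-c2c(OC)cc(OC)cc2OC)c(OC)c1 | intermediate
11 | 3-(4-hydroxy-2,6-dimethoxyphenoxy)-5-methoxy-4-[(2′,4,4′,6,6′-pentamethoxy-[1,1′-biphenyl]-2-yl)oxy]phenol | Oc1cc(Oc2c(OC)cc(O)cc2OC)c(Oc2cc(OC)cc(OC)c2-c2c(OC)cc(OC)cc2OC)c(OC)c1 | intermediate
12 | 2′-[2,4-dihydroxy-6-(2,4,6-trihydroxyphenoxy)phenoxy]-[1,1′-biphenyl]-2,4,4′,6,6′-pentol | Oc1cc(O)c(Oc2cc(O)cc(O)c2Oc2cc(O)cc(O)c2-c2c(O)cc(O)cc2O)c(O)c1 | target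

**Step count and risks**

Total steps: 6. Longest linear sequence: 6 (from 5-iodovanillin).

The three steps most likely to fail:

Step 2 (oxidative cyclisation). The peracid may attack the aldehyde (premature Baeyer–Villiger), and the strong acid may promote condensation or hydroxylation of the very electron-rich ring C before the iodine is oxidised. The fallback avoids trivalent iodine altogether. It sets out from 3, which is coupled with syringaldehyde 6 in an Ullmann diaryl ether synthesis (CuI, picolinic acid, K3PO4, DMSO, 90 °C) to give 3-(4-formyl-2,6-dimethoxyphenoxy)-4-(3,5-dimethoxyphenoxy)-5-methoxybenzaldehyde F1. Rings A and B of this compound are deactivated by their formyl groups, so N-iodosuccinimide (cat. TFA, MeCN, 0 °C) iodinates only ring C, mainly ortho to the aryloxy group and para to a methoxy group. The route is rejoined at 7.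

Step 3 (the proposed new ring opening). The hindered, weakly nucleophilic phenoxide may react slowly, or opening may occur at the wrong C–I bond. The fallback uses only known chemistry and sets out from 5. Anion exchange with KI (aqueous MeOH) gives 3-formyl-1,6,8-trimethoxydibenzo[b,e][1,4]iodaoxin-5-ium iodide F2. Thermolysis of this salt (DMF, 130 °C), the classical ring opening of cyclic iodonium halides, gives 3-iodo-4-(2-iodo-3,5-dimethoxyphenoxy)-5-methoxybenzaldehyde F3, the same diiodide whichever C–I bond the iodide breaks. An Ullmann coupling with 6 (CuI, picolinic acid, K3PO4, DMSO, 80–90 °C) then takes place at the ring B iodide, which has one ortho substituent and a formyl group, in preference to the di-ortho-substituted, electron-rich ring C iodide. The route is rejoined at 7.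

Step 4 (tetra-ortho-substituted Suzuki coupling). Protodeboronation of 8 may outrun transmetalation at the crowded palladium centre. The fallback is a Negishi coupling and sets out from 7. 1,3,5-Trimethoxybenzene is lithiated (n-BuLi, THF, 0 °C → rt) to (2,4,6-trimethoxyphenyl)lithium F4, which is transmetalated with ZnCl2 to chlorido(2,4,6-trimethoxyphenyl)zinc F5. This reagent cannot protodeboronate and tolerates aryl aldehydes; it is coupled with 7 using Pd2(dba)3 and RuPhos in THF at 60 °C. The route is rejoined at 9.

**Further compounds**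
F1 | step 2 | 3-(4-formyl-2,6-dimethoxyphenoxy)-4-(3,5-dimethoxyphenoxy)-5-methoxybenzaldehyde | O=Cc1cc(Oc2c(OC)cc(C=O)cc2OC)c(Oc2cc(OC)cc(OC)c2)c(OC)c1
F2 | step 3 | 3-formyl-1,6,8-trimethoxydibenzo[b,e][1,4]iodaoxin-5-ium iodide | O=Cc1cc2c(c(OC)c1)Oc1cc(OC)cc(OC)c1[I+]2.[I-]
F3 | step 3 | 3-iodo-4-(2-iodo-3,5-dimethoxyphenoxy)-5-methoxybenzaldehyde | O=Cc1cc(I)c(Oc2cc(OC)cc(OC)c2I)c(OC)c1
F4 | step 4 | (2,4,6-trimethoxyphenyl)lithium | [Li]c1c(OC)cc(OC)cc1OC
F5 | step 4 | chlorido(2,4,6-trimethoxyphenyl)zinc | Cl[Zn]c1c(OC)cc(OC)cc1OC
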